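## Structural features

The target is a flavone: a phloroglucinol-type ring A fused to a γ-pyranone ring C, with a 2,4-dihydroxyphenyl ring B on C2 and free hydroxyls at C5, C7, C2' and C4'. C6, the ring A carbon between the C5 and C7 hydroxyls, carries a lavandulyl chain: C1''H2 is bonded to ring A, C2'' bears an isopropenyl group, and C3''H2–C4''H=C5''(CH3)2 forms a prenyl arm. C2'' is the only stereocenter, (S). It has no neighbouring stereocenter and no heteroatom, and its three carbon substituents are sterically similar, so no resident group helps to set it. The fragile parts are the 1,1-disubstituted and trisubstituted alkenes, which lie within reach of the C5 and C7 hydroxyls (acid or electrophiles would close chroman or dihydrofuran rings, and hydrogenolysis is excluded), the electron-rich, easily over-halogenated ring A, and the chelated 5-hydroxy-4-ketone. The real difficulties are the enantioselective construction of C2'' and the placement of the chain at C6 and not at C8. The key step exploits the fact that C2'' is joined to exactly three carbon groups, C1''H2–ring A, C3''H2–C4''H=C5'' and isopropenyl. A vinyl group on boron supplies C2'' and C3'', the ring A benzyl group migrates to C2'', an alkenyl electrophile adds C4'' and C5'', and the boron left on C2'' holds the place of the isopropenyl group. The local symmetry of ring A (two equivalent oxygens ortho to C6, a third para to it) settles the C6/C8 question.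

## Logic of the disconnections

**27 ⇒ 26.** Only the four O–CH2 bonds of acetal protecting groups are cut; no skeletal bond changes. The hydroxyls at C5 and C7 would trap any cation or iodonium ion formed at the chain alkenes, and free phenols do not survive the organolithium steps. The gain is one global final operation on a neutral precursor. The demand is an acetal cleavage mild enough to spare both alkenes.

**26 ⇒ 20 + 23.** C4a–C4, C4–C3 and O1–C2 are cut, with C4 as a one-carbon carbonyl unit. This divides the molecule into a ring A/side-chain half and a ring B half at the last skeletal step. 20 is monocyclic and 23 is two steps from 21. The forward step must form the acylpalladium faster than it alkynylates directly, and must close ring C in the 6-endo sense.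

**20 ⇒ 19 ⇒ 18.** The C–I bond and then the O–Si bond are cut. In 19 the free hydroxyl is para to the chain and the two ortho positions are equivalent, so halogenation at either gives the same compound and the chain must end at C6 after annulation. The demand is mono-iodination without attack on the alkenes. The two ether groups beside the chain leave no hydroxyl that could cyclise.

**18 ⇒ 13 + 14.** The C2''–C(isopropenyl) bond is cut. A secondary C–B bond can be exchanged for an alkenyl group with retention, so the stereocenter is held at a configurationally stable C–B stage and never next to a carbonyl. The gain is that the stereocenter problem becomes that of a simple secondary boronate. The forward step must be stereoretentive, and the electrophile must react at the alkenyl borate faster than at the prenyl alkene.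

**13 ⇒ 7 + 11 + 9.** C1''–C2'' and C3''–C4'' are cut. C2'' then arises from three achiral pieces in one catalytic enantioselective operation. This removes the stereocenter and two skeletal bonds at once. The demand is that the 1,2-shift of a bulky benzylic group outruns its direct transfer to palladium, and that face selection by the catalyst is high.

**7 ⇒ 3 + 4, then 3 ⇒ 2 ⇒ 1.** The C(aryl)–C1'' bond is cut, then four O–C and O–Si protecting bonds. The carbon between the two acetal ethers of 3 is the most acidic ring position, and 4 delivers C1'' together with boron. The gain is a return to a symmetric triol. The demands are regioselective metalation and a monosilylation that differentiates one of three equal hydroxyls.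

**9 ⇒ 8, 11 ⇒ 10, 23 ⇒ 22 ⇒ 21.** These cut a C–O(sulfonyl) bond, a C–Li bond, and one C–C bond plus two O–C bonds. Each partner comes from a bulk chemical in one or two steps. The only special demand is that 11 be free of halide.

## Other disconnections considered

**Alternative 1:** ring A by a vinylogous Claisen closure on a pyranone.
- **Cut:** C4a–C5, with C5 and C7 coming from an ester and a ketone.
- **Forward step:** the pyranonyl β-keto ester A1 is treated with a hindered base such as LiN(SiMe3)2. The extended enolate reaches through the pyranone, its C4a carbon attacks the ester carbonyl, and loss of methanol and enolisation give A2. The allyl ethers of A2 would then be removed with Pd(PPh3)4 and a soft nucleophile.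
- **In favour:** the chain is fixed at C6 by connectivity, which equals the chosen plan (fixed there by symmetry). Ring A needs no protecting groups and the last deprotection is neutral, which is better than the acidic step 13.
- **Against:** the most acidic hydrogen of A1 is the one between ketone and ester. The reacting species would therefore be a dianion whose ester is flanked by an enolate and is a poor electrophile. C-acylation at the pyranone carbon competes with O-acylation and with base attack on the pyranone. Making A1 needs alkylation of a β-keto ester with a β-branched lavandulyl electrophile, a slow substitution. C2'' must come from a separate asymmetric synthesis or resolution.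
- **Comparison:** structurally it builds ring A around a finished chain, whereas the chosen plan buys ring A and builds the chain. Mechanistically it is anionic and substrate-bound, against catalytic and reagent-controlled. On step count it should be longer, since the pyranone, the keto ester and an enantiopure chain must all be made.

**Alternative 2:** ring A by ketene–siloxyalkyne benzannulation on a pyranone.
- **Cut:** C5–C6, C7–C8 and C4a–C5.
- **Forward step:** irradiation of diazo ketone A3 triggers a Wolff rearrangement to a (4-oxopyran-2-yl)ketene. This adds siloxyalkyne A4 in a [2+2] sense, the cyclobutenone opens (4π), and 6π closure onto pyranone C3 with tautomerisation gives A5. Fluoride would then remove the three silyl groups.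
- **In favour:** it is the most convergent ring construction of all, which is better than the chosen plan on that count. The C5/C6/C7 pattern follows from the polarisation of A4, which equals the chosen plan on regiocontrol. No acid is needed and the final desilylation is milder than step 13, which is better.
- **Against:** the C2=C3 bond of a γ-pyranone must act as the vinyl part of the vinylketene, which is a less secure 2π partner than a simple alkene or arene. The 2-aryl-γ-pyranone chromophore absorbs where the diazo ketone is photolysed and has its own photochemistry. A3 needs diazo chemistry on a pyranone acid. A4 needs an enantiopure lavandulyl ester and an ester-to-ynol-ether homologation, so C2'' again comes from elsewhere.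
- **Comparison:** it is superior in convergence and in the mildness of the end game, equal in regiocontrol, and weaker in precedent for the ring-forming partner and in the supply of the stereocenter. The total step count would probably be similar or higher once A4 is made in enantiopure form.

**Alternative 3:** ring C by three-component carbonylative annulation.
- **Cut:** C4a–C4, C4–C3 and O1–C2.
- **Forward step:** iodophenol A6, carbon monoxide and arylacetylene A7 combine under PdCl2(PPh3)2 in Et2NH to give A8. A6, A7 and A8 are identical with 20, 23 and 26.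
- **In favour:** the chosen route uses this same annulation as step 12, so on ring C the two plans are equal by construction. It is convergent, the symmetric phenol makes mono-iodination regiochemically unambiguous, and alkenes and acetals are tolerated.
- **Against:** taken as the strategy-defining step, it leaves the origin of C2'' open. The chain would then be attached as a preformed enantiopure lavandulyl building block to a metallated phloroglucinol ether. That is a slow substitution at a β-branched primary carbon, with competing elimination and O-alkylation. The acid liability of the last step is the same, which is equal.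
- **Comparison:** if an enantiopure lavandulyl electrophile were cheaply at hand, this plan would be shorter than the chosen one, which is a point in its favour. Without it, the chosen plan is the same end game with a catalytic asymmetric construction of the chain placed in front.

Key step: step 6

**Remarks before the steps**

- Remark: 13 and 27 are both (S) although boron is exchanged for carbon with retention. Boron ranks below both methylene carbons at C2'', isopropenyl ranks above them, and the two changes in ranking cancel.
- Assumption: the MandyPhos antipode that leads to (S)-13 is not predicted here. It is to be fixed by correlation (oxidation of a sample of 13 to the secondary alcohol), and the other ligand enantiomer used if needed.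
- Design of the precursor: 7 is freed of LiCl before use and 11 is made free of halide and used in exactly one equivalent, because halide ions inhibit the cationic palladium pathway.
- Design of the precursor: the para oxygen is a TIPS ether (stable to n-BuLi, remote from the lithiation site). The two ortho oxygens are MOM ethers, which direct the metalation, keep the later phenols from cyclising onto the alkenes, and leave only the para hydroxyl free for annulation.

## Route

Step 1
Reactants: 1 phloroglucinol (benzene-1,3,5-triol)
Product: 2 5-{[tri(propan-2-yl)silyl]oxy}benzene-1,3-diol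
Conditions: TIPSCl (1.0 equiv), imidazole (1.5 equiv), anhydrous 1 (3 equiv), DMF, 0 °C → rt
Reagents that add atoms: chlorotri(propan-2-yl)silane, CC(C)[Si](Cl)(C(C)C)C(C)C
Why: Imidazole-promoted silylation of a phenol; the excess of the cheap, water-soluble triol keeps bis-silylation low and is removed by aqueous extraction, and the bulky silyl group is chosen because it survives n-BuLi.

Step 2
Reactants: 2 5-{[tri(propan-2-yl)silyl]oxy}benzene-1,3-diol
Product: 3 [3,5-bis(methoxymethoxy)phenoxy]tri(propan-2-yl)silane
Conditions: MOMCl (2.6 equiv), i-Pr2NEt (3 equiv), CH2Cl2, 0 °C → rt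
Reagents that add atoms: chloro(methoxy)methane, COCCl
Why: O-Alkylation of the two remaining phenols with the chloromethyl ether and a hindered amine base; the aryl silyl ether is stable to these non-nucleophilic conditions.

Step 3
Reactants: 3 [3,5-bis(methoxymethoxy)phenoxy]tri(propan-2-yl)silane; 4 2-(chloromethyl)-4,4,5,5-tetramethyl-1,3,2-dioxaborolane
Product: 7 2-{[2,6-bis(methoxymethoxy)-4-{[tri(propan-2-yl)silyl]oxy}phenyl]methyl}-4,4,5,5-tetramethyl-1,3,2-dioxaborolane, via aryllithium 5 (not isolated), via chloromethyl borate 6 (not isolated)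
Conditions: n-BuLi (1.1 equiv), THF, 0 °C, 1 h; 4 (1.2 equiv), −78 °C → rt, then 45 °C; aqueous wash, chromatography
Reagents that add atoms: none
Why: Directed ortho-metalation: the C–H between the two MOM ethers is activated by both coordinating groups and the positions next to the bulky silyl ether are not, so 5 should form regioselectively. Capture by the boron of 4 gives borate 6, whose aryl group undergoes a 1,2-shift with loss of chloride (Matteson-type homologation).

Step 4
Reactants: 8 isobutyraldehyde (2-methylpropanal)
Product: 9 2-methylprop-1-en-1-yl trifluoromethanesulfonate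
Conditions: Tf2O (1.1 equiv), 2,6-di-tert-butyl-4-methylpyridine (1.2 equiv), CH2Cl2, 0 °C → reflux; filtration, distillation
Reagents that add atoms: trifluoromethanesulfonic anhydride, O=S(=O)(OS(=O)(=O)C(F)(F)F)C(F)(F)F
Why: O-Sulfonylation of the aldehyde followed by loss of its only α-hydrogen to the hindered, non-nucleophilic pyridine gives the enol triflate; the alkene terminus bears two methyl groups, so no geometric isomers can arise.

Step 5
Reactants: 10 tetravinylstannane
Product: 11 vinyllithium
Conditions: n-BuLi (4 equiv), pentane, rt; solid filtered under argon, washed with pentane, dissolved in THF, titrated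
Reagents that add atoms: n-butyllithium, [Li]CCCC
Why: Tin–lithium exchange, driven by the greater stability of the sp2 carbanion and by precipitation of 11 from pentane; it gives the halide-free reagent that step 6 requires.

Step 6
Reactants: 7 the benzylic pinacol boronate of step 3; 11 vinyllithium; 9 2-methylprop-1-en-1-yl trifluoromethanesulfonate
Product: 13 2-[(2S)-1-[2,6-bis(methoxymethoxy)-4-{[tri(propan-2-yl)silyl]oxy}phenyl]-5-methylhex-4-en-2-yl]-4,4,5,5-tetramethyl-1,3,2-dioxaborolane, via vinyl borate 12 (not isolated)
Conditions: 7, 11 (1.0 equiv), THF, 0 °C → rt, 30 min; then 9 (1.2 equiv), Pd(OAc)2 (2 mol %), MandyPhos ligand 1,1′-bis[bis(4-methoxy-3,5-dimethylphenyl)phosphino]-2,2′-bis[(dimethylamino)(phenyl)methyl]ferrocene (2.4 mol %, antipode leading to (S)-13), THF, 60 °C, 16 h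
Reagents that add atoms: none
Why: Addition of 11 to the boron of 7 gives the four-coordinate vinyl borate 12, and oxidative addition of 9 to the zerovalent palladium–MandyPhos complex gives a cationic alkenyl divalent palladium species (triflate does not coordinate and no halide is present) that binds the vinyl group of 12. Binding triggers a 1,2-metallate shift in which the benzylic carbon C1'' moves from boron to C2'' anti to palladium while palladium bonds to C3''; reductive elimination of the resulting alkylpalladium with the 2-methylpropenyl ligand then forms C3''–C4'' and returns zerovalent palladium. The closest known reaction type is the enantioselective three-component conjunctive cross-coupling of alkyl(vinyl) and aryl(vinyl) pinacol borates with alkenyl and aryl triflates; only the substrate is new, a primary benzylic migrating group flanked by two ortho ether groups. No ring is closed. The one new stereocenter, C2'', is set by the enantiofacial binding of the vinyl borate to the chiral bisphosphine–palladium complex, since the migration is stereospecifically anti to the metal. The step needs selectivity for the metallate shift over direct transfer of the benzyl or vinyl group to palladium and over β-hydride elimination: the saturated pinacolato borate offers no free site for transmetalation, the electron-rich benzyl group should migrate readily, and the wide-bite-angle ligand speeds reductive elimination. The MOM and silyl ethers are inert to one equivalent of 11 and to the neutral coupling conditions.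

Step 7
Reactants: 13 the (S)-secondary pinacol boronate of step 6; 14 2-bromopropene
Product: 18 {3,5-bis(methoxymethoxy)-4-[(2S)-5-methyl-2-(prop-1-en-2-yl)hex-4-en-1-yl]phenoxy}tri(propan-2-yl)silane, via isopropenyllithium 15 (not isolated), via alkenyl borate 16 (not isolated), via β-iodoalkyl boronic ester 17 (not isolated)
Conditions: 14 (1.3 equiv), t-BuLi (2.6 equiv), THF, −78 °C; 13, −78 °C, 30 min; I2 (1.4 equiv), THF/MeOH, −78 °C; NaOMe (3 equiv), MeOH, −78 °C → rt; aq. Na2S2O3
Reagents that add atoms: none
Why: Zweifel olefination: bromine–lithium exchange gives 15, which adds to boron to give borate 16; iodine attacks the electron-rich alkenyl borate (far more nucleophilic than the prenyl alkene), C2'' migrates from boron to carbon to give 17, and methoxide triggers anti elimination of boron and iodide to the 1,1-disubstituted alkene. The migrating carbon keeps its configuration and no carbonyl or allyl-metal stage is involved, so the (S) centre is carried over unchanged.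

Step 8
Reactants: 18 the lavandulyl aryl silyl ether of step 7
Product: 19 3,5-bis(methoxymethoxy)-4-[(2S)-5-methyl-2-(prop-1-en-2-yl)hex-4-en-1-yl]phenol
Conditions: TBAF (1.1 equiv), THF, 0 °C
Reagents that add atoms: none
Why: Fluoride cleavage of an aryl silyl ether; MOM ethers and alkenes are inert, and any silyl ether already lost to NaOMe in step 7 converges on 19 here.

Step 9
Reactants: 19 the para-hydroxy lavandulyl arene of step 8
Product: 20 2-iodo-3,5-bis(methoxymethoxy)-4-[(2S)-5-methyl-2-(prop-1-en-2-yl)hex-4-en-1-yl]phenol
Conditions: I2 (1.0 equiv, slow addition), NaHCO3 (2 equiv), THF/H2O (1:1), 0 °C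
Reagents that add atoms: iodine, II
Why: Electrophilic aromatic iodination of the phenoxide, which should react with iodine far faster than the isolated alkenes. The two positions ortho to the hydroxyl are equivalent, so only the stoichiometry has to be held, and the MOM ethers beside the chain leave no hydroxyl that could close onto an iodonium ion.

Step 10
Reactants: 21 2,4-dihydroxybenzaldehyde
Product: 22 2,4-bis(methoxymethoxy)benzaldehyde
Conditions: MOMCl (3 equiv), K2CO3 (4 equiv), acetone, reflux
Reagents that add atoms: chloro(methoxy)methane, COCCl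
Why: O-Alkylation of both phenols; K2CO3 in refluxing acetone also alkylates the hydrogen-bonded 2-hydroxyl.

Step 11
Reactants: 22 2,4-bis(methoxymethoxy)benzaldehyde
Product: 23 1-ethynyl-2,4-bis(methoxymethoxy)benzene
Conditions: dimethyl (1-diazo-2-oxopropyl)phosphonate (1.3 equiv), K2CO3 (2 equiv), MeOH, rt
Reagents that add atoms: dimethyl (1-diazo-2-oxopropyl)phosphonate, COP(=O)(OC)C(=[N+]=[N-])C(C)=O
Why: Seyferth–Gilbert homologation with the Ohira–Bestmann reagent: methanolysis releases the diazomethylphosphonate anion, which olefinates the aldehyde, and loss of N2 with 1,2-hydrogen shift gives the terminal alkyne under conditions that leave the MOM ethers untouched.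

Step 12
Reactants: 20 the ortho-iodophenol of step 9; 23 1-ethynyl-2,4-bis(methoxymethoxy)benzene
Product: 26 5,7-bis(methoxymethoxy)-2-[2,4-bis(methoxymethoxy)phenyl]-6-[(2S)-5-methyl-2-(prop-1-en-2-yl)hex-4-en-1-yl]-4H-chromen-4-one, via alkynone 24 (not isolated), via diethylamino enone 25 (not isolated)
Conditions: CO (1 atm), 23 (1.5 equiv), PdCl2(PPh3)2 (5 mol %), dppp (5 mol %), thiourea (5 mol %), DBU (1.5 equiv), Et2NH, 40–50 °C
Reagents that add atoms: carbon monoxide, [C-]#[O+]
Why: Carbonylative Sonogashira-type coupling with in situ annulation: oxidative addition of the C–I bond to zerovalent palladium, CO insertion and coupling of the acylpalladium with the alkyne give 24. Conjugate addition of Et2NH gives 25, and the phenol closes ring C by 6-endo addition–elimination, which is why the flavone and not the 5-exo aurone is expected. O1 comes from the hydroxyl para to the chain, so the chain ends at C6.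

Step 13
Reactants: 26 the tetrakis(methoxymethyl) flavone of step 12
Product: 27 2-(2,4-dihydroxyphenyl)-5,7-dihydroxy-6-[(2S)-5-methyl-2-(prop-1-en-2-yl)hex-4-en-1-yl]-4H-chromen-4-one (target)
Conditions: 3 M aq. HCl, MeOH, 45 °C, stopped at full conversion; NaHCO3
Reagents that add atoms: none
Why: Acid-catalysed acetal exchange of the four aryl MOM ethers with methanol. The chromone carbonyl lowers the nucleophilicity of the C5 hydroxyl (hydrogen bond) and the C7 hydroxyl (vinylogous acid), which with the mild temperature should hold back protonation of the alkenes and chroman formation; C2'' cannot epimerise under these conditions.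

## Compound list

1 | phloroglucinol (benzene-1,3,5-triol) | Oc1cc(O)cc(O)c1 | starting material
2 | 5-{[tri(propan-2-yl)silyl]oxy}benzene-1,3-diol | CC(C)[Si](Oc1cc(O)cc(O)c1)(C(C)C)C(C)C | intermediate
3 | [3,5-bis(methoxymethoxy)phenoxy]tri(propan-2-yl)silane | COCOc1cc(OCOC)cc(O[Si](C(C)C)(C(C)C)C(C)C)c1 | intermediate
4 | 2-(chloromethyl)-4,4,5,5-tetramethyl-1,3,2-dioxaborolane | ClCB1OC(C)(C)C(C)(C)O1 | starting material
5 | [2,6-bis(methoxymethoxy)-4-{[tri(propan-2-yl)silyl]oxy}phenyl]lithium | [Li]c1c(OCOC)cc(O[Si](C(C)C)(C(C)C)C(C)C)cc1OCOC | intermediate (not isolated)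
6 | lithium (chloromethyl)[2,6-bis(methoxymethoxy)-4-{[tri(propan-2-yl)silyl]oxy}phenyl](2,3-dimethylbutane-2,3-diolato)borate | [Li+].ClC[B-]1(c2c(OCOC)cc(O[Si](C(C)C)(C(C)C)C(C)C)cc2OCOC)OC(C)(C)C(C)(C)O1 | intermediate (not isolated)
7 | 2-{[2,6-bis(methoxymethoxy)-4-{[tri(propan-2-yl)silyl]oxy}phenyl]methyl}-4,4,5,5-tetramethyl-1,3,2-dioxaborolane | CC1(C)OB(Cc2c(OCOC)cc(O[Si](C(C)C)(C(C)C)C(C)C)cc2OCOC)OC1(C)C | intermediate
8 | isobutyraldehyde (2-methylpropanal) | CC(C)C=O | starting material
9 | 2-methylprop-1-en-1-yl trifluoromethanesulfonate | CC(C)=COS(=O)(=O)C(F)(F)F | intermediate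
10 | tetravinylstannane | C=C[Sn](C=C)(C=C)C=C | starting material
11 | vinyllithium | [Li]C=C | intermediate
12 | lithium {[2,6-bis(methoxymethoxy)-4-{[tri(propan-2-yl)silyl]oxy}phenyl]methyl}(ethenyl)(2,3-dimethylbutane-2,3-diolato)borate | [Li+].C=C[B-]1(Cc2c(OCOC)cc(O[Si](C(C)C)(C(C)C)C(C)C)cc2OCOC)OC(C)(C)C(C)(C)O1 | intermediate (not isolated)
13 | 2-[(2S)-1-[2,6-bis(methoxymethoxy)-4-{[tri(propan-2-yl)silyl]oxy}phenyl]-5-methylhex-4-en-2-yl]-4,4,5,5-tetramethyl-1,3,2-dioxaborolane | CC1(C)OB([C@@H](CC=C(C)C)Cc2c(OCOC)cc(O[Si](C(C)C)(C(C)C)C(C)C)cc2OCOC)OC1(C)C | intermediate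
14 | 2-bromopropene | C=C(C)Br | starting material
15 | isopropenyllithium (prop-1-en-2-yllithium) | [Li]C(C)=C | intermediate (not isolated)
16 | lithium {(2S)-1-[2,6-bis(methoxymethoxy)-4-{[tri(propan-2-yl)silyl]oxy}phenyl]-5-methylhex-4-en-2-yl}(prop-1-en-2-yl)(2,3-dimethylbutane-2,3-diolato)borate | [Li+].C=C(C)[B-]1([C@@H](CC=C(C)C)Cc2c(OCOC)cc(O[Si](C(C)C)(C(C)C)C(C)C)cc2OCOC)OC(C)(C)C(C)(C)O1 | intermediate (not isolated)
17 | 2-[(3S)-3-{[2,6-bis(methoxymethoxy)-4-{[tri(propan-2-yl)silyl]oxy}phenyl]methyl}-1-iodo-2,6-dimethylhept-5-en-2-yl]-4,4,5,5-tetramethyl-1,3,2-dioxaborolane (both epimers at C2) | CC(CI)(B1OC(C)(C)C(C)(C)O1)[C@@H](CC=C(C)C)Cc1c(OCOC)cc(O[Si](C(C)C)(C(C)C)C(C)C)cc1OCOC | intermediate (not isolated)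
18 | {3,5-bis(methoxymethoxy)-4-[(2S)-5-methyl-2-(prop-1-en-2-yl)hex-4-en-1-yl]phenoxy}tri(propan-2-yl)silane | C=C(C)[C@@H](CC=C(C)C)Cc1c(OCOC)cc(O[Si](C(C)C)(C(C)C)C(C)C)cc1OCOC | intermediate
19 | 3,5-bis(methoxymethoxy)-4-[(2S)-5-methyl-2-(prop-1-en-2-yl)hex-4-en-1-yl]phenol | C=C(C)[C@@H](CC=C(C)C)Cc1c(OCOC)cc(O)cc1OCOC | intermediate
20 | 2-iodo-3,5-bis(methoxymethoxy)-4-[(2S)-5-methyl-2-(prop-1-en-2-yl)hex-4-en-1-yl]phenol | C=C(C)[C@@H](CC=C(C)C)Cc1c(OCOC)cc(O)c(I)c1OCOC | intermediate
21 | 2,4-dihydroxybenzaldehyde | O=Cc1ccc(O)cc1O | starting material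
22 | 2,4-bis(methoxymethoxy)benzaldehyde | COCOc1ccc(C=O)c(OCOC)c1 | intermediate
23 | 1-ethynyl-2,4-bis(methoxymethoxy)benzene | C#Cc1ccc(OCOC)cc1OCOC | intermediate
24 | 1-{6-hydroxy-2,4-bis(methoxymethoxy)-3-[(2S)-5-methyl-2-(prop-1-en-2-yl)hex-4-en-1-yl]phenyl}-3-[2,4-bis(methoxymethoxy)phenyl]prop-2-yn-1-one | C=C(C)[C@@H](CC=C(C)C)Cc1c(OCOC)cc(O)c(C(=O)C#Cc2ccc(OCOC)cc2OCOC)c1OCOC | intermediate (not isolated)
25 | 3-(diethylamino)-1-{6-hydroxy-2,4-bis(methoxymethoxy)-3-[(2S)-5-methyl-2-(prop-1-en-2-yl)hex-4-en-1-yl]phenyl}-3-[2,4-bis(methoxymethoxy)phenyl]prop-2-en-1-one (alkene geometry not defined) | C=C(C)[C@@H](CC=C(C)C)Cc1c(OCOC)cc(O)c(C(=O)C=C(N(CC)CC)c2ccc(OCOC)cc2OCOC)c1OCOC | intermediate (not isolated)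
26 | 5,7-bis(methoxymethoxy)-2-[2,4-bis(methoxymethoxy)phenyl]-6-[(2S)-5-methyl-2-(prop-1-en-2-yl)hex-4-en-1-yl]-4H-chromen-4-one | C=C(C)[C@@H](CC=C(C)C)Cc1c(OCOC)cc2oc(-c3ccc(OCOC)cc3OCOC)cc(=O)c2c1OCOC | intermediate
27 | 2-(2,4-dihydroxyphenyl)-5,7-dihydroxy-6-[(2S)-5-methyl-2-(prop-1-en-2-yl)hex-4-en-1-yl]-4H-chromen-4-one | C=C(C)[C@@H](CC=C(C)C)Cc1c(O)cc2oc(-c3ccc(O)cc3O)cc(=O)c2c1O | target

## Step count and least certain steps

Total step count: 13 (steps 1–13, including the preparation of 9, 11 and 23).
Longest linear sequence: 9 steps from 1 (steps 1, 2, 3, 6, 7, 8, 9, 12, 13).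

**Step 6 (key step).** The most likely failure is direct transfer of the benzyl or vinyl group from boron to palladium without the 1,2-shift, giving plain cross-coupling. A slow shift of the bulky benzyl group could also let β-hydride elimination and a less face-selective pathway compete, eroding the enantiomeric purity. Protonolysis of the electron-rich benzylic borate is a further loss.

The fallback is a lithiation–borylation with a chiral carbenoid. It sets out from 7 and comes back at 13. Commercial 4-methylpent-3-en-1-ol is converted with N,N-di(propan-2-yl)carbamoyl chloride and Et3N (toluene, reflux) into 4-methylpent-3-en-1-yl N,N-di(propan-2-yl)carbamate F1. Deprotonation with s-BuLi and (+)-sparteine in Et2O at −78 °C should give the configurationally stable (1R)-1-lithio-4-methylpent-3-en-1-yl N,N-di(propan-2-yl)carbamate F2. This takes up 7 with retention to give lithium {[2,6-bis(methoxymethoxy)-4-{[tri(propan-2-yl)silyl]oxy}phenyl]methyl}{(1R)-1-[(dipropan-2-ylcarbamoyl)oxy]-4-methylpent-3-en-1-yl}(2,3-dimethylbutane-2,3-diolato)borate F3. On warming (MgBr2·OEt2 if the shift is slow) the benzyl group migrates with inversion, expels the carbamate and gives 13. The (+)-diamine is specified because the (S)-lithio species from (−)-sparteine would end as the (R)-boronate after retention in the capture and inversion in the shift. The fallback costs a stoichiometric chiral diamine but leaves 7, step 7 and all later steps unchanged.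

**Step 13.** The most likely failure is protonation of the isopropenyl or prenyl double bond and capture of the cation by the C5 or C7 hydroxyl (chroman formation), or addition of methanol to the alkenes, during the time needed to cleave four acetals.

The fallback is an aprotic silyl-transfer deprotection in two stages. It sets out from 26 and comes back at 27. Treatment of 26 with TMSOTf and 2,2′-bipyridyl in CH2Cl2 at 0 °C → rt exchanges each aryl acetal for a silyl ether by way of an N-(methoxymethyl)pyridinium salt, with no free protic acid. This should give 5,7-bis(trimethylsilyloxy)-2-[2,4-bis(trimethylsilyloxy)phenyl]-6-[(2S)-5-methyl-2-(prop-1-en-2-yl)hex-4-en-1-yl]-4H-chromen-4-one F4. The labile aryl silyl ethers are then hydrolysed with water at neutral pH to 27.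

**Step 12.** The most likely failure is slow oxidative addition at the di-ortho-substituted, electron-rich C–I bond. Alkyne dimerisation, CO-free alkynylation with closure to a 2-arylbenzofuran, or 5-exo closure to the aurone could then take over.

The fallback is a stepwise acylation that avoids carbon monoxide. It sets out from 20 and 23 and comes back at 24, which is carried to 26 by Et2NH as in step 12.
- 20 is silylated (TBSCl, imidazole, DMF) to tert-butyl{2-iodo-3,5-bis(methoxymethoxy)-4-[(2S)-5-methyl-2-(prop-1-en-2-yl)hex-4-en-1-yl]phenoxy}dimethylsilane F5.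
- Iodine–magnesium exchange with i-PrMgCl·LiCl (THF, −20 °C) gives {6-[tert-butyl(dimethyl)silyl]oxy-2,4-bis(methoxymethoxy)-3-[(2S)-5-methyl-2-(prop-1-en-2-yl)hex-4-en-1-yl]phenyl}magnesium chloride F6.
- Separately, 23 is deprotonated with n-BuLi and acylated with N-methoxy-N-methylcarbamoyl chloride to 3-[2,4-bis(methoxymethoxy)phenyl]-N-methoxy-N-methylprop-2-ynamide F7.
- Addition of F6 to F7 should give, through the stable chelated adduct, 1-{6-[tert-butyl(dimethyl)silyl]oxy-2,4-bis(methoxymethoxy)-3-[(2S)-5-methyl-2-(prop-1-en-2-yl)hex-4-en-1-yl]phenyl}-3-[2,4-bis(methoxymethoxy)phenyl]prop-2-yn-1-one F8.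
- TBAF in THF containing Et2NH removes the silyl group to give 24, which closes through 25 to 26.

**Step 9.** The most likely failure is over-iodination at the second ortho position, or attack of electrophilic iodine on the trisubstituted alkene, if the phenoxide reacts less cleanly than expected.

The fallback is directed metalation in place of electrophilic substitution. It sets out from 18 and comes back at 20. Treatment of 18 with s-BuLi and TMEDA in THF at −78 °C should remove the ring hydrogen ortho to a MOM ether and give {2,4-bis(methoxymethoxy)-3-[(2S)-5-methyl-2-(prop-1-en-2-yl)hex-4-en-1-yl]-6-{[tri(propan-2-yl)silyl]oxy}phenyl}lithium F9. The low temperature guards against silyl migration and lateral metalation. Quenching with I2 at −78 °C gives {2-iodo-3,5-bis(methoxymethoxy)-4-[(2S)-5-methyl-2-(prop-1-en-2-yl)hex-4-en-1-yl]phenoxy}tri(propan-2-yl)silane F10. TBAF in THF at 0 °C then gives 20. No electrophilic iodine meets a free phenol or remains once the aryllithium is consumed.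

## Further compounds

F1 | step 6 | 4-methylpent-3-en-1-yl N,N-di(propan-2-yl)carbamate | CC(C)=CCCOC(=O)N(C(C)C)C(C)C
F2 | step 6 | (1R)-1-lithio-4-methylpent-3-en-1-yl N,N-di(propan-2-yl)carbamate | [Li][C@H](CC=C(C)C)OC(=O)N(C(C)C)C(C)C
F3 | step 6 | lithium {[2,6-bis(methoxymethoxy)-4-{[tri(propan-2-yl)silyl]oxy}phenyl]methyl}{(1R)-1-[(dipropan-2-ylcarbamoyl)oxy]-4-methylpent-3-en-1-yl}(2,3-dimethylbutane-2,3-diolato)borate | [Li+].CC1(C)O[B-](Cc2c(OCOC)cc(O[Si](C(C)C)(C(C)C)C(C)C)cc2OCOC)([C@H](CC=C(C)C)OC(=O)N(C(C)C)C(C)C)OC1(C)C
F4 | step 13 | 5,7-bis(trimethylsilyloxy)-2-[2,4-bis(trimethylsilyloxy)phenyl]-6-[(2S)-5-methyl-2-(prop-1-en-2-yl)hex-4-en-1-yl]-4H-chromen-4-one | C=C(C)[C@@H](CC=C(C)C)Cc1c(O[Si](C)(C)C)cc2oc(-c3ccc(O[Si](C)(C)C)cc3O[Si](C)(C)C)cc(=O)c2c1O[Si](C)(C)C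
F5 | step 12 | tert-butyl{2-iodo-3,5-bis(methoxymethoxy)-4-[(2S)-5-methyl-2-(prop-1-en-2-yl)hex-4-en-1-yl]phenoxy}dimethylsilane | C=C(C)[C@@H](CC=C(C)C)Cc1c(OCOC)cc(O[Si](C)(C)C(C)(C)C)c(I)c1OCOC
F6 | step 12 | {6-[tert-butyl(dimethyl)silyl]oxy-2,4-bis(methoxymethoxy)-3-[(2S)-5-methyl-2-(prop-1-en-2-yl)hex-4-en-1-yl]phenyl}magnesium chloride | C=C(C)[C@@H](CC=C(C)C)Cc1c(OCOC)cc(O[Si](C)(C)C(C)(C)C)c([Mg]Cl)c1OCOC
F7 | step 12 | 3-[2,4-bis(methoxymethoxy)phenyl]-N-methoxy-N-methylprop-2-ynamide | CON(C)C(=O)C#Cc1ccc(OCOC)cc1OCOC
F8 | step 12 | 1-{6-[tert-butyl(dimethyl)silyl]oxy-2,4-bis(methoxymethoxy)-3-[(2S)-5-methyl-2-(prop-1-en-2-yl)hex-4-en-1-yl]phenyl}-3-[2,4-bis(methoxymethoxy)phenyl]prop-2-yn-1-one | C=C(C)[C@@H](CC=C(C)C)Cc1c(OCOC)cc(O[Si](C)(C)C(C)(C)C)c(C(=O)C#Cc2ccc(OCOC)cc2OCOC)c1OCOC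
F9 | step 9 | {2,4-bis(methoxymethoxy)-3-[(2S)-5-methyl-2-(prop-1-en-2-yl)hex-4-en-1-yl]-6-{[tri(propan-2-yl)silyl]oxy}phenyl}lithium | C=C(C)[C@@H](CC=C(C)C)Cc1c(OCOC)cc(O[Si](C(C)C)(C(C)C)C(C)C)c([Li])c1OCOC
F10 | step 9 | {2-iodo-3,5-bis(methoxymethoxy)-4-[(2S)-5-methyl-2-(prop-1-en-2-yl)hex-4-en-1-yl]phenoxy}tri(propan-2-yl)silane | C=C(C)[C@@H](CC=C(C)C)Cc1c(OCOC)cc(O[Si](C(C)C)(C(C)C)C(C)C)c(I)c1OCOC
A1 | alternative 1 | methyl 4-{6-[2,4-bis(prop-2-en-1-yloxy)phenyl]-4-oxo-4H-pyran-2-yl}-2-[(2S)-5-methyl-2-(prop-1-en-2-yl)hex-4-en-1-yl]-3-oxobutanoate (epimers at C2 of the butanoate) | COC(=O)C(C[C@H](CC=C(C)C)C(C)=C)C(=O)Cc1cc(=O)cc(-c2ccc(OCC=C)cc2OCC=C)o1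
A2 | alternative 1 | 2-[2,4-bis(prop-2-en-1-yloxy)phenyl]-5,7-dihydroxy-6-[(2S)-5-methyl-2-(prop-1-en-2-yl)hex-4-en-1-yl]-4H-chromen-4-one | C=C(C)[C@@H](CC=C(C)C)Cc1c(O)cc2oc(-c3ccc(OCC=C)cc3OCC=C)cc(=O)c2c1O
A3 | alternative 2 | 2-[2,4-bis{[tert-butyl(dimethyl)silyl]oxy}phenyl]-6-(diazoacetyl)-4H-pyran-4-one | [N-]=[N+]=CC(=O)c1cc(=O)cc(-c2ccc(O[Si](C)(C)C(C)(C)C)cc2O[Si](C)(C)C(C)(C)C)o1
A4 | alternative 2 | {[(4S)-7-methyl-4-(prop-1-en-2-yl)oct-6-en-1-yn-1-yl]oxy}tri(propan-2-yl)silane | C=C(C)[C@@H](CC=C(C)C)CC#CO[Si](C(C)C)(C(C)C)C(C)C
A5 | alternative 2 | 2-[2,4-bis{[tert-butyl(dimethyl)silyl]oxy}phenyl]-5-hydroxy-6-[(2S)-5-methyl-2-(prop-1-en-2-yl)hex-4-en-1-yl]-7-{[tri(propan-2-yl)silyl]oxy}-4H-chromen-4-one | C=C(C)[C@@H](CC=C(C)C)Cc1c(O[Si](C(C)C)(C(C)C)C(C)C)cc2oc(-c3ccc(O[Si](C)(C)C(C)(C)C)cc3O[Si](C)(C)C(C)(C)C)cc(=O)c2c1O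
A6 | alternative 3 | 2-iodo-3,5-bis(methoxymethoxy)-4-[(2S)-5-methyl-2-(prop-1-en-2-yl)hex-4-en-1-yl]phenol | C=C(C)[C@@H](CC=C(C)C)Cc1c(OCOC)cc(O)c(I)c1OCOC
A7 | alternative 3 | 1-ethynyl-2,4-bis(methoxymethoxy)benzene | C#Cc1ccc(OCOC)cc1OCOC
A8 | alternative 3 | 5,7-bis(methoxymethoxy)-2-[2,4-bis(methoxymethoxy)phenyl]-6-[(2S)-5-methyl-2-(prop-1-en-2-yl)hex-4-en-1-yl]-4H-chromen-4-one | C=C(C)[C@@H](CC=C(C)C)Cc1c(OCOC)cc2oc(-c3ccc(OCOC)cc3OCOC)cc(=O)c2c1OCOC
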